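## Structural features

The target is a flavonol: benzene ring A is fused to the 4-pyranone ring C, and the guaiacyl ring B hangs on C2 by a single C2–C1' bond. It has no stereocentre, so nothing has to be set or protected against epimerisation. Ring A carries three oxygens in a 1,3,5-pattern (O1 at C8a, O5, O7), ring C the enolic O3 next to the C4 carbonyl, and ring B a 3'-methoxy/4'-hydroxy pair. Two of the four hydroxyls of the parent flavonol (O3, O7) are hydrogen sulfate esters and two (O5, O4') are free, so the real difficulty is telling four oxygens apart. The sulfate monoesters are the fragile groups: they hydrolyse under acid and survive only as salts in neutral or basic medium, so they must come after every acidic step, and the last protecting group must leave under neutral conditions. The 3'-methyl ether has to survive, which rules out methyl ethers as protecting groups elsewhere. The 5-OH is chelated to the C4 carbonyl and is a poor nucleophile, so it can stay free during sulfation, whereas O4' needs a mask. The key step uses the ring fusion: C8a bears O1 and its neighbour C4a bears the C4 acyl carbon, with the C5 oxygen next to C4a. This ortho oxygen/acyl pair is what a carboxylic acid delivers across the C4a–C8a triple bond of an aryne polarised by a C5 alkoxy group.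

## Logic of the disconnections

17 to 16: the O4'–CH2Ph bond is cut. A benzyl ether is the one mask that can be removed by hydrogenolysis without acid, so the sulfate esters survive. The forward step must leave the S–O bonds and the C2=C3 bond alone.

16 to 15: the two O–S bonds at O3 and O7 are cut. This removes the fragile groups in one stroke. The forward step must sulfate O3 and O7 and leave the chelated O5 free, and O4' has to be blocked already.

15 to 14: the two acetal O–CH2 bonds on O5 and O7 are cut. Acid-labile acetals on ring A are orthogonal to the benzyl ether on ring B and can be removed before sulfur is introduced. The forward step needs acid that spares the benzyl and methyl ethers.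

14 to 12 (through 13): the O1–C2 bond and the C3–O3 bond are cut, opening ring C to an open-chain enone with a free ortho phenol. Ring closure and C3 oxygenation then happen in one oxidative step. The forward step must close the six-membered ring (attack at the β-carbon) and not the five-membered one.

12 to 6 and 10 (through 11): the O–C8a bond and the C4–C4a bond are cut. This splits the molecule into a ring A block and a ring B/three-carbon block of similar size and delivers the free phenol needed for the next step without a deprotection. The forward step needs the oxygen at the aryne carbon remote from the flanking alkoxy group and the acyl carbon at the near one.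

6 to 3 (through 4 and 5): the C–Si bond and the O–S bond of the triflate are cut. Both come from one ortho-bromophenol by a 1,3 oxygen-to-carbon silyl shift and O-triflation. The forward step needs halogen–lithium exchange faster than any deprotonation.

3 to 2: the C–Br bond is cut. The two positions ortho to the hydroxyl of 2 are equivalent, so only ortho versus para selectivity is required.

2 to 1: two O–CH2 bonds are cut. 1 is symmetric, so only the degree of alkylation has to be controlled.

10 to 7 and 8 (through 9): the O–CH2Ph bond is cut. Alkylation also esterifies the carboxyl group, so a saponification is built into the same operation.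

## Other disconnections considered

Alternative 1: The cut is at C4–C4a and O1–C2, joining 1 directly to the α-benzoyloxy β-ketoester A2.
- Forward step: heating 1 with A2 well above 200 °C acylates a ring carbon of 1 through the ester carbonyl and closes ring C by cyclodehydration onto the aryl ketone, giving A1.
- In its favour: 1 needs no protection and has no regiochemical issue; the C3 oxygen arrives in place, so no oxidative ring closure is needed and the five-membered-ring hazard of the chosen step 6 does not arise. Cleaving the benzoate of A1 would give 15 directly.
- Against it here: the fusion needs very high temperature; the ring carbon can attack the ketone instead and lactonise to the isomeric coumarin; benzoyl migration and benzyl ether loss are possible at that temperature; and A2 itself needs several steps including an α-acyloxylation.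
- Comparison: on step count to 15 and on protecting-group economy this alternative is better than the chosen plan. Both plans form C4–C4a by acyl transfer to a ring A carbon. The chosen plan has regiochemistry built into the aryne and runs at lower temperature, whereas the chromone/coumarin selectivity of the fusion depends on thermal conditions alone.

Alternative 2: The cut is at C4a–C5 and C8–C8a, so ring A is built on a finished ring C.
- Forward step: the bis(silyloxy) diene A5 adds to the sulfonyl-activated C5–C6 double bond of pyranone A4; loss of the sulfonyl and methoxy groups aromatises the new ring and gives A3.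
- In its favour: ring A arrives with free O5 and O7 and needs no protection; the polarity of diene and sulfonyl group fixes the orientation; O3 is already present and differentiated; no aryne precursor is needed.
- Against it here: A4 is a densely substituted pyranone whose assembly would take longer than that of 6; its double bond is part of a vinylogous ester and is a reluctant dienophile; and the O3/O7 differentiation in A3 is not needed, because both are sulfated, so the O3 acetal would be cleaved to reach 15.
- Comparison: on ring A protecting groups this alternative is better. On structure it builds a benzene ring that can be bought, which costs skeletal bonds. On step economy it is likely behind the chosen plan because of A4.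

Alternative 3: The cut is at C4a–C4, C4–C3 and O1–C2, a three-component assembly of ring C.
- Forward step: PdCl2(PPh3)2 with an amine base couples iodophenol A7, carbon monoxide A9 and alkyne A8. Oxidative addition to zerovalent palladium, CO insertion and alkynylation give an ynone, and the phenol then adds 6-endo to give flavone A6.
- In its favour: it is convergent and mild, and A7 is one step shorter to make than 6.
- Against it here: A6 lacks O3, so a separate C3 oxygenation is needed to reach 14; the ynone can also close 5-exo to the aurone skeleton; and A7 poses the same ortho-halogenation problem as 3.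
- Comparison: the step count to 14 is about equal. The mildness of the key step is better than the sealed-tube aryne reaction. The halogenation regiochemistry is an equal point. The chosen plan is ahead in that its product is the substrate for an oxidative ring closure that installs O3 in the same step.

Key step: step 5

Assumption: the sulfate monoesters are drawn as free acids; in the flask 16 and 17 are handled as triethylammonium salts, and the free acid form of 17 is released by a cold pass through a sulfonic acid resin only at the end, because aryl hydrogen sulfates hydrolyse under their own acidity.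

## Route

Step 1
Reactants: 1 phloroglucinol
Product: 2 3,5-bis(methoxymethoxy)phenol
Conditions: MOMCl (2.0 equiv), i-Pr2NEt, THF/CH2Cl2, 0 °C → rt; chromatography
Reagents that add atoms: chloromethyl methyl ether, COCCl
Why: O-alkylation of phenols with an α-chloro ether; 1 is symmetric, so only the degree of alkylation matters, and the bis-ether should be separable from the mono-ether (which can be resubmitted) and the tris-ether.

Step 2
Reactants: 2 3,5-bis(methoxymethoxy)phenol
Product: 3 2-bromo-3,5-bis(methoxymethoxy)phenol
Conditions: NBS (1.0 equiv), i-Pr2NH (0.1 equiv), CH2Cl2, −78 °C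
Reagents that add atoms: N-bromosuccinimide, O=C1CCC(=O)N1Br
Why: Amine-mediated ortho-bromination of a phenol; the N-bromoamine is held by hydrogen bonding to the hydroxyl and should deliver bromine to the adjacent carbon, and the two ortho positions are equivalent.

Step 3
Reactants: 3 2-bromo-3,5-bis(methoxymethoxy)phenol
Product: 6 3,5-bis(methoxymethoxy)-2-(trimethylsilyl)phenyl trifluoromethanesulfonate, via aryl trimethylsilyl ether 4 (not isolated), via lithium 2-(trimethylsilyl)phenoxide 5 (not isolated)
Conditions: HMDS, THF, 70 °C, evaporate; n-BuLi (1.1 equiv), THF, −100 → −80 °C; Tf2O (1.2 equiv), −100 °C → rt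
Reagents that add atoms: hexamethyldisilazane, C[Si](C)(C)N[Si](C)(C)C; trifluoromethanesulfonic anhydride, O=S(=O)(OS(=O)(=O)C(F)(F)F)C(F)(F)F
Why: O-silylation, bromine–lithium exchange and retro-Brook rearrangement (1,3 shift of silicon from oxygen to the lithiated carbon, driven by formation of the phenoxide), then O-triflation; exchange at −100 °C should outrun any lithiation directed by the acetal groups.

Step 4
Reactants: 7 ferulic acid; 8 benzyl bromide
Product: 10 (E)-4-benzyloxy-3-methoxycinnamic acid, via benzyl ester 9 (not isolated)
Conditions: BnBr (2.3 equiv), K2CO3, DMF, 60 °C; then 2 M NaOH aq, MeOH, 60 °C; HCl to pH 2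
Reagents that add atoms: benzyl bromide (reactant 8), BrCc1ccccc1; sodium hydroxide, [Na+].[OH-]
Why: Williamson alkylation of phenoxide and carboxylate followed by saponification of the benzyl ester in the same pot; the (E)-alkene is not affected.

Step 5
Reactants: 6 3,5-bis(methoxymethoxy)-2-(trimethylsilyl)phenyl trifluoromethanesulfonate; 10 (E)-4-benzyloxy-3-methoxycinnamic acid
Product: 12 4-benzyloxy-2'-hydroxy-3-methoxy-4',6'-bis(methoxymethoxy)chalcone, via 3,5-bis(methoxymethoxy)benzyne 11 (not isolated)
Conditions: 6 (1.3 equiv), CsF (4 equiv), THF, 125 °C, sealed tube; then 1 M KOH, MeOH, rt; AcOH, 0 °C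
Reagents that add atoms: none
Why: Fluoride attacks silicon of 6 and triflate leaves, giving 11; the caesium carboxylate of 10 then adds through oxygen to the aryne carbon remote from the flanking methoxymethoxy group, the carbon that becomes C2' of 12 (C8a of the flavone). The aryl anion formed next to that group attacks the ester carbonyl through a four-membered alkoxide, and C–O cleavage moves the cinnamoyl group from oxygen to carbon, giving the phenoxide of 12. The closest known reaction type is the fluoride-induced insertion of arynes from 2-(trimethylsilyl)aryl triflates into the C–O bond of carboxylic acids, α,β-unsaturated acids included, which gives ortho-hydroxyaryl ketones; mechanistically it is an aryne version of the anionic Fries shift. No ring is closed, no stereocentre is made, and the (E)-alkene of 10 is untouched. The regiochemistry is secured by the alkoxy group next to the aryne, whose inductive pull distorts the triple bond so that the nucleophile enters at the far carbon and the charge develops at the near one. Acyl transfer must beat protonation of the aryl anion; the aprotic medium, the high temperature and the Z-ester conformation, which holds the carbonyl carbon near the anion and the β-carbon away from it, favour transfer over protonation and over conjugate addition. Any oxa-Michael closure of the phenoxide onto the enone is reversible, and the alkaline work-up should return the open-chain 12.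

Step 6
Reactants: 12 4-benzyloxy-2'-hydroxy-3-methoxy-4',6'-bis(methoxymethoxy)chalcone
Product: 14 4'-benzyloxy-3-hydroxy-3'-methoxy-5,7-bis(methoxymethoxy)flavone, via trans-dihydroflavonol 13 (not isolated)
Conditions: 30% H2O2, 2 M NaOH aq, MeOH/THF, 0 °C → rt
Reagents that add atoms: hydrogen peroxide, OO
Why: Algar–Flynn–Oyamada reaction: hydroperoxide oxidises the enone of the chalcone phenoxide, the phenoxide closes the six-membered ring at the β-carbon to give racemic trans 13 (anti opening; both centres are erased again), and alkaline peroxide dehydrogenates 13 to the flavonol. The electron-rich ring B should favour attack at the β-carbon.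

Step 7
Reactants: 14 4'-benzyloxy-3-hydroxy-3'-methoxy-5,7-bis(methoxymethoxy)flavone
Product: 15 4'-benzyloxy-3,5,7-trihydroxy-3'-methoxyflavone
Conditions: 3 M HCl, MeOH/THF, 50 °C
Reagents that add atoms: none
Why: Acid-catalysed acetal exchange with methanol removes both methoxymethyl groups; the benzyl and methyl aryl ethers and the flavonol core should be inert to dilute acid at this temperature.

Step 8
Reactants: 15 4'-benzyloxy-3,5,7-trihydroxy-3'-methoxyflavone
Product: 16 4'-O-benzylisorhamnetin 3,7-bis(hydrogen sulfate)
Conditions: SO3·NEt3 (6 equiv), Et3N, DMA, 40 °C; size-exclusion or reversed-phase chromatography (triethylammonium salt)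
Reagents that add atoms: sulfur trioxide–triethylamine complex, CC[N+](CC)(CC)S(=O)(=O)[O-]
Why: O-sulfation with an amine–SO3 complex; the acidic 7-OH and the enolic 3-OH should react, while the 5-OH is held in a six-membered hydrogen-bond chelate with the C4 carbonyl and O4' is blocked.

Step 9
Reactants: 16 4'-O-benzylisorhamnetin 3,7-bis(hydrogen sulfate)
Product: 17 isorhamnetin 3,7-di-O-sulfate
Conditions: H2 (1 atm), 10% Pd/C, MeOH/THF, trace Et3N, rt; filter; Dowex 50WX8 (H+ form), H2O, 0 °C; lyophilise
Reagents that add atoms: none
Why: Hydrogenolysis of the benzyl aryl ether under neutral conditions; sulfate monoester anions and the push–pull C2=C3 bond should not be reduced at 1 atm, and the cold resin pass gives the acid form.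

## Compound list

1 | phloroglucinol | Oc1cc(O)cc(O)c1 | starting material
2 | 3,5-bis(methoxymethoxy)phenol | COCOc1cc(O)cc(OCOC)c1 | intermediate
3 | 2-bromo-3,5-bis(methoxymethoxy)phenol | COCOc1cc(O)c(Br)c(OCOC)c1 | intermediate
4 | [2-bromo-3,5-bis(methoxymethoxy)phenoxy]trimethylsilane | COCOc1cc(O[Si](C)(C)C)c(Br)c(OCOC)c1 | intermediate
5 | lithium 3,5-bis(methoxymethoxy)-2-(trimethylsilyl)phenoxide | [Li+].COCOc1cc([O-])c([Si](C)(C)C)c(OCOC)c1 | intermediate
6 | 3,5-bis(methoxymethoxy)-2-(trimethylsilyl)phenyl trifluoromethanesulfonate | COCOc1cc(OCOC)c([Si](C)(C)C)c(OS(=O)(=O)C(F)(F)F)c1 | intermediate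
7 | ferulic acid | COc1cc(/C=C/C(=O)O)ccc1O | starting material
8 | benzyl bromide | BrCc1ccccc1 | starting material
9 | benzyl (E)-4-benzyloxy-3-methoxycinnamate | COc1cc(/C=C/C(=O)OCc2ccccc2)ccc1OCc1ccccc1 | intermediate
10 | (E)-4-benzyloxy-3-methoxycinnamic acid | COc1cc(/C=C/C(=O)O)ccc1OCc1ccccc1 | intermediate
11 | 3,5-bis(methoxymethoxy)benzyne | COCOC1=CC(OCOC)=CC#C1 | intermediate
12 | 4-benzyloxy-2'-hydroxy-3-methoxy-4',6'-bis(methoxymethoxy)chalcone, (E) | O=C(/C=C/c1ccc(OCc2ccccc2)c(OC)c1)c1c(O)cc(OCOC)cc1OCOC | intermediate
13 | trans-4'-benzyloxy-3-hydroxy-3'-methoxy-5,7-bis(methoxymethoxy)flavanone, racemic, (2R,3R) enantiomer drawn | O=C1c2c(OCOC)cc(OCOC)cc2O[C@H](c2ccc(OCc3ccccc3)c(OC)c2)[C@H]1O | intermediate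
14 | 4'-benzyloxy-3-hydroxy-3'-methoxy-5,7-bis(methoxymethoxy)flavone | COCOc1cc(OCOC)c2c(=O)c(O)c(-c3ccc(OCc4ccccc4)c(OC)c3)oc2c1 | intermediate
15 | 4'-benzyloxy-3,5,7-trihydroxy-3'-methoxyflavone | COc1cc(-c2oc3cc(O)cc(O)c3c(=O)c2O)ccc1OCc1ccccc1 | intermediate
16 | 4'-O-benzylisorhamnetin 3,7-bis(hydrogen sulfate) | COc1cc(-c2oc3cc(OS(=O)(=O)O)cc(O)c3c(=O)c2OS(=O)(=O)O)ccc1OCc1ccccc1 | intermediate
17 | isorhamnetin 3,7-di-O-sulfate | COc1cc(-c2oc3cc(OS(=O)(=O)O)cc(O)c3c(=O)c2OS(=O)(=O)O)ccc1O | target

## Step count and least certain steps

Total: 9 steps. Longest linear sequence: 8 steps (1 → 2 → 3 → 6 → 12 → 14 → 15 → 16 → 17; steps 1, 2, 3, 5, 6, 7, 8, 9).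

Step 5 (key step). The most likely failure is protonation of the aryl anion before the acyl shift, which stops the sequence at the aryl ester. The anion is crowded, flanked by the ester oxygen and a methoxymethoxy group, and bifluoride is present as a proton source. Arylation of the product phenoxide by a second aryne would also cost material. Fallback, by anionic acylation: 10 would be coupled with N,O-dimethylhydroxylamine hydrochloride (EDC, i-Pr2NEt, CH2Cl2) to the Weinreb amide (E)-3-(4-benzyloxy-3-methoxyphenyl)-N-methoxy-N-methylprop-2-enamide F1. 3 would be converted with n-BuLi (2.2 equiv, THF, −78 °C) into its O,C-dilithio derivative by deprotonation and bromine–lithium exchange, and addition of F1 should give, after aqueous work-up, the ketone. The fallback sets out from 3 and 10 and returns at 12.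

Step 6. The likely failure is closure of the five-membered ring: attack of the phenoxide at the α-carbon of the oxidised enone, which leads into the aurone manifold. The 6'-alkoxy group twists the carbonyl out of the ring plane and is known to favour this. Fallback, separating ring closure from oxygenation: 12 would be cyclised (NaOAc, EtOH, reflux) to racemic 4'-benzyloxy-3'-methoxy-5,7-bis(methoxymethoxy)flavanone F2. F2 would be dehydrogenated with catalytic Pd(OCOCF3)2 (divalent palladium) in DMSO under O2 at 80 °C to 4'-benzyloxy-3'-methoxy-5,7-bis(methoxymethoxy)flavone F3. Dimethyldioxirane in acetone/CH2Cl2 at 0 °C would give the racemic 2,3-epoxide of the flavone F4, and a trace of TsOH would isomerise it to the 3-hydroxyflavone. The fallback sets out from 12 and returns at 14.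

Step 2. The likely failure is bromination para to the hydroxyl, at the carbon between the two acetal groups, and double bromination; all three ring positions are strongly activated. Fallback, by directed metalation, which also replaces step 3:
- 2 would be carbamoylated (Et2NCOCl, K2CO3, MeCN, reflux) to 3,5-bis(methoxymethoxy)phenyl N,N-diethylcarbamate F5.
- F5 would be lithiated with s-BuLi/TMEDA (THF, −78 °C) at the carbon between the carbamate and an acetal group, where two directing groups cooperate and the carbamate is the stronger, and quenched with TMSCl to 3,5-bis(methoxymethoxy)-2-(trimethylsilyl)phenyl N,N-diethylcarbamate F6.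
- Cp2Zr(H)Cl (Schwartz reagent), THF, rt, would cleave the carbamate reductively to 3,5-bis(methoxymethoxy)-2-(trimethylsilyl)phenol F7.
- Tf2O/pyridine (CH2Cl2, 0 °C) would give the triflate.

The fallback sets out from 2 and returns at 6.

Step 8. The likely failure is incomplete sulfation at O3, which is hindered and hydrogen-bonded to the carbonyl, or sulfation creeping onto O5 under forcing conditions; the charged products are hard to separate. Fallback, through neutral protected sulfates: 15 would be treated with 2,2,2-trichloroethyl chlorosulfate (Et3N, DMAP, THF, 0 °C → rt) to give the 3,7-bis(2,2,2-trichloroethyl sulfate) diester of 4'-O-benzylisorhamnetin F8, which can be purified on silica. Zn dust with HCO2NH4 in MeOH at rt would then remove both trichloroethyl groups by reductive fragmentation. The fallback sets out from 15 and returns at 16 (as its ammonium salt).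

## Further compounds

F1 | step 5 | (E)-3-(4-benzyloxy-3-methoxyphenyl)-N-methoxy-N-methylprop-2-enamide | CON(C)C(=O)/C=C/c1ccc(OCc2ccccc2)c(OC)c1
F2 | step 6 | 4'-benzyloxy-3'-methoxy-5,7-bis(methoxymethoxy)flavanone, racemic | COCOc1cc(OCOC)c2c(c1)OC(c1ccc(OCc3ccccc3)c(OC)c1)CC2=O
F3 | step 6 | 4'-benzyloxy-3'-methoxy-5,7-bis(methoxymethoxy)flavone | COCOc1cc(OCOC)c2c(=O)cc(-c3ccc(OCc4ccccc4)c(OC)c3)oc2c1
F4 | step 6 | 2-(4-benzyloxy-3-methoxyphenyl)-2,3-epoxy-5,7-bis(methoxymethoxy)chroman-4-one, racemic | COCOc1cc(OCOC)c2c(c1)OC1(c3ccc(OCc4ccccc4)c(OC)c3)OC1C2=O
F5 | step 2 | 3,5-bis(methoxymethoxy)phenyl N,N-diethylcarbamate | CCN(CC)C(=O)Oc1cc(OCOC)cc(OCOC)c1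
F6 | step 2 | 3,5-bis(methoxymethoxy)-2-(trimethylsilyl)phenyl N,N-diethylcarbamate | CCN(CC)C(=O)Oc1cc(OCOC)cc(OCOC)c1[Si](C)(C)C
F7 | step 2 | 3,5-bis(methoxymethoxy)-2-(trimethylsilyl)phenol | COCOc1cc(O)c([Si](C)(C)C)c(OCOC)c1
F8 | step 8 | 4'-O-benzylisorhamnetin 3,7-bis(2,2,2-trichloroethyl sulfate) | COc1cc(-c2oc3cc(OS(=O)(=O)OCC(Cl)(Cl)Cl)cc(O)c3c(=O)c2OS(=O)(=O)OCC(Cl)(Cl)Cl)ccc1OCc1ccccc1
A1 | alternative 1 | 3-benzoyloxy-4'-benzyloxy-5,7-dihydroxy-3'-methoxyflavone | COc1cc(-c2oc3cc(O)cc(O)c3c(=O)c2OC(=O)c2ccccc2)ccc1OCc1ccccc1
A2 | alternative 1 | ethyl 2-benzoyloxy-3-(4-benzyloxy-3-methoxyphenyl)-3-oxopropanoate, racemic | CCOC(=O)C(OC(=O)c1ccccc1)C(=O)c1ccc(OCc2ccccc2)c(OC)c1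
A3 | alternative 2 | 4'-benzyloxy-5,7-dihydroxy-3'-methoxy-3-(methoxymethoxy)flavone | COCOc1c(-c2ccc(OCc3ccccc3)c(OC)c2)oc2cc(O)cc(O)c2c1=O
A4 | alternative 2 | 2-(4-benzyloxy-3-methoxyphenyl)-3-(methoxymethoxy)-5-(phenylsulfonyl)-4H-pyran-4-one | COCOc1c(-c2ccc(OCc3ccccc3)c(OC)c2)occ(S(=O)(=O)c2ccccc2)c1=O
A5 | alternative 2 | 1-methoxy-1,3-bis(trimethylsilyloxy)buta-1,3-diene | COC(O[Si](C)(C)C)=CC(=C)O[Si](C)(C)C
A6 | alternative 3 | 4'-benzyloxy-3'-methoxy-5,7-bis(methoxymethoxy)flavone | COCOc1cc(OCOC)c2c(=O)cc(-c3ccc(OCc4ccccc4)c(OC)c3)oc2c1
A7 | alternative 3 | 2-iodo-3,5-bis(methoxymethoxy)phenol | COCOc1cc(O)c(I)c(OCOC)c1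
A8 | alternative 3 | 1-benzyloxy-4-ethynyl-2-methoxybenzene | C#Cc1ccc(OCc2ccccc2)c(OC)c1
A9 | alternative 3 | carbon monoxide | [C-]#[O+]
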